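The route rests on annulating the dihydrofuran (ring B) onto ring A in one operation. Ring A bears O1 on C7a, C3 on C3a and hydrogen on C4. These three adjacent positions are the imprint of a 1,2-benzdiyne equivalent that takes up first a nucleophile and then an ene partner. An (R,E)-1-arylbut-2-enyl alkoxide adds to a 3-triflyloxyaryne at C7a and the C4 triflate departs. The second aryne then engages the propenyl group in an intramolecular ene reaction, so O1–C7a, C3–C3a, ring B and the C3 stereocentre arise together. The precursors are methyl 4-silyl-2,3-bis(triflyloxy)benzoate and the allylic alcohol, used as its trimethylsilyl ether.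

Key step: step 8

Remark on the chemistry: the target SMILES reads as (2R,3S), with the C2 aryl and C3 CH2OH groups trans. Benzofuran numbering (O1, C2, C3, C3a, C4–C7, C7a) is used for the bicyclic compounds and for the ring-A atoms of the silyl bis-triflate (benzoate C4-Si = C7a, C3-OTf = C3a, C2-OTf = C4, C1-CO2Me = C5). The C3 descriptor is R in the vinyl and formyl compounds and S in the hydroxymethyl compounds only because CIP ranks change; the spatial arrangement stays the same.

Step 1
Reactants: 1 catechol
Product: 2 1,2-bis(methoxymethoxy)benzene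
Conditions: NaH (2.4 equiv), MOMCl (2.4 equiv), DMF, 0 °C → rt
Reagents that add atoms: chloromethyl methyl ether, COCCl
Why: Williamson-type O-alkylation of the catechol dianion installs two acetal ethers that resist organolithium reagents and are strong ortho-directing groups.

Step 2
Reactants: 2 1,2-bis(methoxymethoxy)benzene
Product: 4 [2,3-bis(methoxymethoxy)phenyl]trimethylsilane, via aryllithium 3 (not isolated)
Conditions: n-BuLi, TMEDA, Et2O, 0 °C → rt; TMSCl, −78 °C → rt
Reagents that add atoms: chlorotrimethylsilane, C[Si](C)(C)Cl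
Why: Directed ortho-metalation at one of the two equivalent positions next to an OMOM group gives a single silane, and silicon is introduced before the carboxyl carbon because an ester would not survive butyllithium.

Step 3
Reactants: 4 [2,3-bis(methoxymethoxy)phenyl]trimethylsilane
Product: 6 methyl 2,3-bis(methoxymethoxy)-4-(trimethylsilyl)benzoate, via aryllithium 5 (not isolated)
Conditions: s-BuLi, TMEDA, THF, −78 °C; cannulated into ClCO2Me (3 equiv), THF, −78 °C → rt
Reagents that add atoms: methyl chloroformate, COC(=O)Cl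
Why: A second directed ortho-metalation can occur only at the one remaining position beside an OMOM group (the future C5), and inverse addition to excess chloroformate suppresses attack of the aryllithium on the new ester.

Step 4
Reactants: 6 methyl 2,3-bis(methoxymethoxy)-4-(trimethylsilyl)benzoate
Product: 7 methyl 2,3-dihydroxy-4-(trimethylsilyl)benzoate
Conditions: conc. HCl (cat.), MeOH, 40 °C
Reagents that add atoms: none
Why: Acid-catalysed acetal exchange with methanol frees both phenols, and the ester para to silicon slows ipso-protonation so that the aryl–silicon bond should survive dilute acid.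

Step 5
Reactants: 7 methyl 2,3-dihydroxy-4-(trimethylsilyl)benzoate
Product: 8 methyl 2,3-bis(trifluoromethylsulfonyloxy)-4-(trimethylsilyl)benzoate
Conditions: Tf2O (2.6 equiv), pyridine (6 equiv), CH2Cl2, 0 °C → rt
Reagents that add atoms: trifluoromethanesulfonic anhydride, O=S(=O)(OS(=O)(=O)C(F)(F)F)C(F)(F)F
Why: Standard O-sulfonylation of both phenols gives an o-silylaryl triflate with a second triflate beside it, and placing silicon at the end of the Si/OTf/OTf row leaves only one possible first elimination.

Step 6
Reactants: 9 propyne; 10 3,4,5-trimethoxybenzaldehyde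
Product: 13 (R,E)-1-(3,4,5-trimethoxyphenyl)but-2-en-1-ol, via propenylborane 11 (not isolated), via propenylzinc 12 (not isolated)
Conditions: Cy2BH (from BH3·SMe2, cyclohexene), 9 (condensed), toluene, 0 °C → rt, excess 9 purged; Me2Zn, −78 °C; (+)-MIB (5 mol %), 10, −10 °C; aq NH4Cl
Reagents that add atoms: none
Why: syn-Hydroboration fixes the E geometry and boron–zinc exchange retains it; the ligand-accelerated catalytic asymmetric alkenylzinc addition with (+)-3-exo-morpholinoisoborneol (the antipode of the ligand that gives (S)-carbinols from aryl aldehydes) then delivers the propenyl group to the Re face and sets the (R) carbinol centre, the future C2.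

Step 7
Reactants: 13 (R,E)-1-(3,4,5-trimethoxyphenyl)but-2-en-1-ol
Product: 14 (R,E)-trimethyl{[1-(3,4,5-trimethoxyphenyl)but-2-en-1-yl]oxy}silane
Conditions: TMSCl, imidazole, CH2Cl2, 0 °C; filtration through Et3N-deactivated silica
Reagents that add atoms: chlorotrimethylsilane, C[Si](C)(C)Cl
Why: Routine O-silylation under non-acidic conditions leaves the ionisable carbinol centre intact and gives a proton-free alkoxide source, since a free O–H would protonate the C3a carbanion and stop the cascade after the first addition.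

Step 8
Reactants: 8 methyl 2,3-bis(trifluoromethylsulfonyloxy)-4-(trimethylsilyl)benzoate; 14 (R,E)-trimethyl{[1-(3,4,5-trimethoxyphenyl)but-2-en-1-yl]oxy}silane
Product: 18 methyl (2R,3R)-2-(3,4,5-trimethoxyphenyl)-3-vinyl-2,3-dihydrobenzofuran-5-carboxylate, via potassium alkoxide 15 (not isolated), via triflyloxyaryne 16 (not isolated), via alkoxyaryne 17 (not isolated)
Conditions: KF (spray-dried, 5 equiv), 18-crown-6 (5 equiv), THF, 0 °C; 14 (1 equiv) + 8 (1.3 equiv) in THF added over 2 h; then rt
Reagents that add atoms: none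
Why: Proposed new method: fluoride frees alkoxide 15 from 14 without any proton donor and desilylates C7a of 8, and because the only leaving group next to that carbon is the C3a triflate, a single aryne, 3-triflyloxyaryne 16, can form. The inductively withdrawing C4 triflate polarises the C7a–C3a triple bond so that 15 attacks the remote carbon C7a (bond O1–C7a), and the C3a carbanion so formed ejects the C4 triflate to give aryne 17 (C3a≡C4), which has the allylic ether on one side and the ester on the other. In 17 the (E)-propenyl unit acts as ene donor through a six-membered array (C3a, C4, H, CH2, CH, C3): C3 bonds to C3a, one methyl hydrogen ends on C4 and the double bond shifts outward to a vinyl group, a 5-exo closure of ring B that is the only one the two-atom O1–C2 tether allows. The closest known reaction types are the nucleophile–ene domino annulation of 1,2-benzdiyne equivalents with sulfonamide anions, which gives indolines, and the intramolecular aryne–ene cyclisation of simple o-silylaryl triflates; the oxygen nucleophile and the unsymmetrical ester-bearing precursor are new. C2 keeps the configuration of 13 because its C–O bond is never broken, and it controls C3: with the trimethoxyphenyl group pseudo-equatorial in the envelope-shaped transition state, the carbon that becomes the vinyl group turns to the opposite ring face, which should give the 2,3-trans (2R,3R) isomer. The step needs a regioselective first addition, secured by the C4 triflate, and chemoselectivity for aryne carbon over ester and sulfonyl centres and for ene closure over a second addition, both served by slow co-addition that keeps the alkoxide concentration low.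

Step 9
Reactants: 18 methyl (2R,3R)-2-(3,4,5-trimethoxyphenyl)-3-vinyl-2,3-dihydrobenzofuran-5-carboxylate
Product: 20 [(2R,3S)-2-(3,4,5-trimethoxyphenyl)-2,3-dihydrobenzofuran-3,5-diyl]dimethanol, via aldehyde 19 (not isolated)
Conditions: K2OsO4·2H2O (2 mol %), NaIO4 (4 equiv), 2,6-lutidine, dioxane/H2O, rt; extraction, toluene azeotrope; LiAlH4, THF, 0 °C → rt
Reagents that add atoms: sodium periodate, [Na+].[O-]I(=O)(=O)=O
Why: Lemieux–Johnson cleavage attacks only the terminal alkene and spares the electron-rich arene, which ozone might not, and immediate hydride reduction of the crude β-aryloxy aldehyde together with the ester leaves no time for enolisation or ring opening at C3, so both stereocentres are kept.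

Step 10
Reactants: 20 [(2R,3S)-2-(3,4,5-trimethoxyphenyl)-2,3-dihydrobenzofuran-3,5-diyl]dimethanol
Product: 22 ethyl (E)-3-[(2R,3S)-3-(hydroxymethyl)-2-(3,4,5-trimethoxyphenyl)-2,3-dihydrobenzofuran-5-yl]acrylate, via aldehyde 21 (not isolated)
Conditions: activated MnO2 (15 equiv), Ph3P=CHCO2Et (1.3 equiv), CH2Cl2, rt → reflux
Reagents that add atoms: ethyl (triphenylphosphoranylidene)acetate, CCOC(=O)C=P(c1ccccc1)(c1ccccc1)c1ccccc1
Why: In this tandem oxidation–Wittig reaction MnO2 oxidises only the benzylic alcohol, and the stabilised ylide traps aldehyde 21 as it forms to give the (E)-cinnamate.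

Step 11
Reactants: 22 ethyl (E)-3-[(2R,3S)-3-(hydroxymethyl)-2-(3,4,5-trimethoxyphenyl)-2,3-dihydrobenzofuran-5-yl]acrylate
Product: 23 (E)-3-[(2R,3S)-3-(hydroxymethyl)-2-(3,4,5-trimethoxyphenyl)-2,3-dihydrobenzofuran-5-yl]prop-2-en-1-ol
Conditions: i-Bu2AlH (4 equiv), CH2Cl2, −78 → 0 °C; aq Rochelle salt
Reagents that add atoms: none
Why: 1,2-Reduction of the unsaturated ester with i-Bu2AlH gives the allylic alcohol without touching the alkene geometry or the stereocentres, and one extra equivalent is consumed by the free hydroxyl.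

Compound list
1 | catechol | Oc1ccccc1O | starting material
2 | 1,2-bis(methoxymethoxy)benzene | COCOc1ccccc1OCOC | intermediate
3 | [2,3-bis(methoxymethoxy)phenyl]lithium | [Li]c1cccc(OCOC)c1OCOC | intermediate
4 | [2,3-bis(methoxymethoxy)phenyl]trimethylsilane | COCOc1cccc([Si](C)(C)C)c1OCOC | intermediate
5 | [2,3-bis(methoxymethoxy)-4-(trimethylsilyl)phenyl]lithium | [Li]c1ccc([Si](C)(C)C)c(OCOC)c1OCOC | intermediate
6 | methyl 2,3-bis(methoxymethoxy)-4-(trimethylsilyl)benzoate | COC(=O)c1ccc([Si](C)(C)C)c(OCOC)c1OCOC | intermediate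
7 | methyl 2,3-dihydroxy-4-(trimethylsilyl)benzoate | COC(=O)c1ccc([Si](C)(C)C)c(O)c1O | intermediate
8 | methyl 2,3-bis(trifluoromethylsulfonyloxy)-4-(trimethylsilyl)benzoate | COC(=O)c1ccc([Si](C)(C)C)c(OS(=O)(=O)C(F)(F)F)c1OS(=O)(=O)C(F)(F)F | intermediate
9 | propyne | CC#C | starting material
10 | 3,4,5-trimethoxybenzaldehyde | COc1cc(C=O)cc(OC)c1OC | starting material
11 | dicyclohexyl[(E)-prop-1-enyl]borane | C/C=C/B(C1CCCCC1)C1CCCCC1 | intermediate
12 | methyl[(E)-prop-1-enyl]zinc | C/C=C/[Zn]C | intermediate
13 | (R,E)-1-(3,4,5-trimethoxyphenyl)but-2-en-1-ol | COc1cc([C@@H](/C=C/C)O)cc(OC)c1OC | intermediate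
14 | (R,E)-trimethyl{[1-(3,4,5-trimethoxyphenyl)but-2-en-1-yl]oxy}silane | COc1cc([C@@H](/C=C/C)O[Si](C)(C)C)cc(OC)c1OC | intermediate
15 | potassium (R,E)-1-(3,4,5-trimethoxyphenyl)but-2-en-1-olate | COc1cc([C@@H](/C=C/C)[O-])cc(OC)c1OC.[K+] | intermediate
16 | methyl 3,4-didehydro-2-(trifluoromethylsulfonyloxy)benzoate | COC(=O)C1=C(OS(=O)(=O)C(F)(F)F)C#CC=C1 | intermediate
17 | methyl 2,3-didehydro-4-{[(R,E)-1-(3,4,5-trimethoxyphenyl)but-2-en-1-yl]oxy}benzoate | COc1cc([C@@H](/C=C/C)OC2=CC=C(C(=O)OC)C#C2)cc(OC)c1OC | intermediate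
18 | methyl (2R,3R)-2-(3,4,5-trimethoxyphenyl)-3-vinyl-2,3-dihydrobenzofuran-5-carboxylate (2,3-trans) | COc1cc([C@@H]2Oc3ccc(C(=O)OC)cc3[C@H]2C=C)cc(OC)c1OC | intermediate
19 | methyl (2R,3R)-3-formyl-2-(3,4,5-trimethoxyphenyl)-2,3-dihydrobenzofuran-5-carboxylate | COc1cc([C@@H]2Oc3ccc(C(=O)OC)cc3[C@H]2C=O)cc(OC)c1OC | intermediate
20 | [(2R,3S)-2-(3,4,5-trimethoxyphenyl)-2,3-dihydrobenzofuran-3,5-diyl]dimethanol | COc1cc([C@@H]2Oc3ccc(CO)cc3[C@H]2CO)cc(OC)c1OC | intermediate
21 | (2R,3S)-3-(hydroxymethyl)-2-(3,4,5-trimethoxyphenyl)-2,3-dihydrobenzofuran-5-carbaldehyde | COc1cc([C@@H]2Oc3ccc(C=O)cc3[C@H]2CO)cc(OC)c1OC | intermediate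
22 | ethyl (E)-3-[(2R,3S)-3-(hydroxymethyl)-2-(3,4,5-trimethoxyphenyl)-2,3-dihydrobenzofuran-5-yl]acrylate | COc1cc([C@@H]2Oc3ccc(/C=C/C(=O)OCC)cc3[C@H]2CO)cc(OC)c1OC | intermediate
23 | (E)-3-[(2R,3S)-3-(hydroxymethyl)-2-(3,4,5-trimethoxyphenyl)-2,3-dihydrobenzofuran-5-yl]prop-2-en-1-ol (CNP0077408.1) | COc1cc([C@@H]2Oc3ccc(/C=C/CO)cc3[C@H]2CO)cc(OC)c1OC | target

Total steps: 11. Longest linear sequence: 9 (steps 1–5 and 8–11).

Steps most likely to fail

1. Step 8.
- What may go wrong: the alkoxide may attack the ester carbonyl or a sulfonyl sulfur instead of the aryne. The C3a carbanion may be protonated or suffer sulfonyl migration before the triflate leaves. The second aryne may be intercepted by alkoxide or fluoride before ene closure. Facial selectivity at C3 may be weak.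
- Fallback (known chemistry, sets out from 10, rejoins at 22): ring B is closed through the C2–C3 bond by carbenoid C–H insertion.
- NaBH4 in MeOH reduces 10 to 3,4,5-trimethoxybenzyl alcohol F1.
- Mitsunobu etherification (PPh3, DIAD, THF) with purchased methyl 2-(5-bromo-2-hydroxyphenyl)acetate (COC(=O)Cc1cc(Br)ccc1O) gives methyl 2-[5-bromo-2-(3,4,5-trimethoxybenzyloxy)phenyl]acetate F2.
- Regitz diazo transfer (p-acetamidobenzenesulfonyl azide, DBU, MeCN) gives methyl 2-[5-bromo-2-(3,4,5-trimethoxybenzyloxy)phenyl]-2-diazoacetate F3.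
- A chiral dirhodium tetracarboxylate such as Rh2(S-PTTL)4, or its antipode if that is the one leading to the (2R) series, promotes enantioselective intramolecular insertion into a benzylic C–H bond. This should give the cis ester methyl (2R,3S)-5-bromo-2-(3,4,5-trimethoxyphenyl)-2,3-dihydrobenzofuran-3-carboxylate F4.
- NaOMe in MeOH epimerises C3 to the more stable trans ester methyl (2R,3R)-5-bromo-2-(3,4,5-trimethoxyphenyl)-2,3-dihydrobenzofuran-3-carboxylate F5.
- LiBH4 in THF gives [(2R,3S)-5-bromo-2-(3,4,5-trimethoxyphenyl)-2,3-dihydrobenzofuran-3-yl]methanol F6.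
- A Heck reaction with ethyl acrylate (Pd(OAc)2, P(o-tol)3, Et3N, DMF, 100 °C) gives 22.

2. Step 6.
- What may go wrong: the small alkyne may be hydroborated twice, methyl transfer from zinc may compete, and enantioselectivity with this electron-rich aldehyde may be insufficient.
- Fallback (sets out from 10, rejoins at 13): the carbinol centre is secured by kinetic resolution instead of asymmetric C–C bond formation.
- MeC≡CMgBr in THF adds to 10 to give racemic 1-(3,4,5-trimethoxyphenyl)but-2-yn-1-ol F7.
- Alkoxide-directed trans-hydroalumination with NaAlH2(OCH2CH2OMe)2 in THF gives racemic (E)-1-(3,4,5-trimethoxyphenyl)but-2-en-1-ol F8.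
- Sharpless kinetic resolution follows (Ti(OiPr)4, D-(−)-diisopropyl tartrate, t-BuOOH 0.6 equiv, 4 Å sieves, CH2Cl2, −20 °C). It should epoxidise the (S)-enantiomer faster, to (R)-[(2R,3R)-3-methyloxiran-2-yl](3,4,5-trimethoxyphenyl)methanol F9, and leave 13 for chromatographic separation.

3. Step 3.
- What may go wrong: the aryllithium may add to the newly formed ester, or acylation at the crowded carbanion may be sluggish.
- Fallback (sets out from 4, rejoins at 6): acylation is replaced by halogenation and catalytic carbonylation.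
- Aryllithium 5, generated as in the main route, is quenched with I2 to give [4-iodo-2,3-bis(methoxymethoxy)phenyl]trimethylsilane F10.
- Palladium-catalysed methoxycarbonylation (Pd(OAc)2, dppf, CO 1 atm, MeOH, Et3N, DMF, 70 °C) converts F10 into 6.

Further compounds
F1 | step 8 | 3,4,5-trimethoxybenzyl alcohol | COc1cc(CO)cc(OC)c1OC
F2 | step 8 | methyl 2-[5-bromo-2-(3,4,5-trimethoxybenzyloxy)phenyl]acetate | COC(=O)Cc1cc(Br)ccc1OCc1cc(OC)c(OC)c(OC)c1
F3 | step 8 | methyl 2-[5-bromo-2-(3,4,5-trimethoxybenzyloxy)phenyl]-2-diazoacetate | COC(=O)C(=[N+]=[N-])c1cc(Br)ccc1OCc1cc(OC)c(OC)c(OC)c1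
F4 | step 8 | methyl (2R,3S)-5-bromo-2-(3,4,5-trimethoxyphenyl)-2,3-dihydrobenzofuran-3-carboxylate (cis) | COc1cc([C@@H]2Oc3ccc(Br)cc3[C@@H]2C(=O)OC)cc(OC)c1OC
F5 | step 8 | methyl (2R,3R)-5-bromo-2-(3,4,5-trimethoxyphenyl)-2,3-dihydrobenzofuran-3-carboxylate (trans) | COc1cc([C@@H]2Oc3ccc(Br)cc3[C@H]2C(=O)OC)cc(OC)c1OC
F6 | step 8 | [(2R,3S)-5-bromo-2-(3,4,5-trimethoxyphenyl)-2,3-dihydrobenzofuran-3-yl]methanol | COc1cc([C@@H]2Oc3ccc(Br)cc3[C@H]2CO)cc(OC)c1OC
F7 | step 6 | racemic 1-(3,4,5-trimethoxyphenyl)but-2-yn-1-ol | CC#CC(O)c1cc(OC)c(OC)c(OC)c1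
F8 | step 6 | racemic (E)-1-(3,4,5-trimethoxyphenyl)but-2-en-1-ol | C/C=C/C(O)c1cc(OC)c(OC)c(OC)c1
F9 | step 6 | (R)-[(2R,3R)-3-methyloxiran-2-yl](3,4,5-trimethoxyphenyl)methanol | C[C@H]1O[C@@H]1[C@H](O)c2cc(OC)c(OC)c(OC)c2
F10 | step 3 | [4-iodo-2,3-bis(methoxymethoxy)phenyl]trimethylsilane | COCOc1c(I)ccc([Si](C)(C)C)c1OCOC
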